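## Structural features

The target is an achiral 2-arylbenzofuran. Ring A (benzo ring, C3a to C7a) is fused to ring B (furan, O1, C2, C3), and benzofuran C2 is bonded to C5 of a 2,2-dimethylchroman made of ring C (benzene ring, C4a to C8a) and ring D (dihydropyran, O1, C2, C3, C4). Ring A carries hydroxyls on C4 and C6 and a 2-methylbut-3-en-2-yl group on C7, wedged between the C6 hydroxyl and the furan oxygen at C7a. Ring C carries one hydroxyl on C7, meta to both the biaryl carbon C5 and the ether carbon C8a. There is no stereocentre, so the problems are regiochemical and chemoselective only.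

The fragile parts are:
- the terminal alkene on a quaternary benzylic carbon next to a phenol, which rules out hydrogenolysis and is exposed to acid (ring closure onto the alkene, ipso-protonation with loss of the side chain);
- three electron-rich phenolic rings, open to oxidants and to electrophiles such as formaldehyde equivalents;
- the tertiary alkyl aryl ether of ring D, open to Lewis acids.

The real difficulty is the contiguous 1,2,3-pattern on ring C, that is C5 (biaryl), C4a (alkyl arm) and C8a (ether oxygen) with the second oxygen at C7. A cationic chroman annulation on a 5-aryl resorcinol would have to choose between two ortho carbons. The key step exploits that C4a and C5 are an ortho and ipso pair on a ring whose two oxygens (C7, C8a) both sit meta to C5. A 3,5-dioxygenated aryl iodide is therefore symmetric and its two ortho C–H bonds are identical. Ortho-alkylation (C4a–C4) and ipso-arylation (chroman C5 to benzofuran C2) then need no regiochemical decision, and only one oxygen lies next to the arm to close ring D.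

## Logic of the disconnections

**20 to 19.** The two O–benzyl bonds on O4 and O6 of ring A are cut. These oxygens must stay masked while acid closes ring D, because a free O6 next to the 2-methylbut-3-en-2-yl group could add to the alkene. The gain is only a protecting-group change. The demand is a debenzylation that uses neither hydrogen nor a warm Brønsted acid.

**19 to 17 (through 18).** The O1–C2 bond of ring D is cut, together with two O–CH2OMe bonds and one O–Si bond. Ring D opens to a tertiary carbinol arm on C4a, and ring C becomes a resorcinol in which only one oxygen is adjacent to the arm. This removes a ring and makes the ring C fragment symmetric one step further back. The forward step needs an acid strong enough to ionise the tertiary carbinol but mild enough for the alkene and the benzyl ethers.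

**17 to 14 + 16 + 11.** The aryl–alkyl bond C4a–C4 and the biaryl bond (chroman C5 to benzofuran C2) are cut in one operation. This gives three fragments of similar size, one of them symmetric. The forward step must alkylate once, not twice, and must alkylate before the biaryl coupling. Three design points serve this:
- in 11 boron stays as the pinacol ester, which transmetalates and protodeboronates more slowly than the free acid;
- in 16 the carbinol is silylated, so that carbonate cannot close it to an oxetane;
- in 14 the oxygens carry small, base-stable acetal groups that fall off in the same acid that closes ring D.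

**11 to 9 (through 10).** The C2–B bond is cut. Bromine on C2 gives an unambiguous site for metalation. The demand is exchange at low temperature, faster than any deprotonation.

**9 to 8 to 7.** The furan O1–C2 bond is cut, then the C2=C3 double bond. Ring B is unravelled to a salicylaldehyde, so the benzofuran problem becomes that of a tetrasubstituted phenol. The forward steps need an olefination that tolerates a free, hydrogen-bonded phenol and a C–O coupling that leaves one bromine.

**7 to 5 (through 6).** The C3a–CHO bond is cut. In 5 only one ortho carbon is free, so a phenoxide-directed formylation has no choice to make; it must ignore the carbon between the two benzyloxy groups.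

**5 to 3 (through 4) to 1 + 2.** The bond between C7 and the quaternary carbon is cut as a [3,3] shift, then the O–CH2 bond of the allyl ether. The hindered tertiary alkyl group is traced back to an O-alkylation of a symmetric phenol. The rearrangement must stop at the ortho carbon.

**14 to 13 to 12, and 16 to 15.** Only oxygen-protecting groups are exchanged. The methyl ethers of 12 cannot be removed late in the synthesis, so they are replaced early.

## Other disconnections considered

**Alternative 1:**
- Cut: three bonds of ring A (C4–C5, C6–C7, C3a–C4). What remains is a 2,5-disubstituted furan that already carries the whole chroman and an α-branched acyl chloride, A2, plus the siloxyalkyne A3.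
- Forward key step: triethylamine would convert A2 into the furyl(tert-alkyl)ketene. A [2+2] cycloaddition with A3 would give a 3-siloxycyclobutenone. Heating would open it (four-electron electrocyclic opening) to a dienylketene, which closes (six-electron electrocyclisation) onto furan C3 and tautomerises to A1. This is a benzannulation of the Danheiser type.
- In favour: the tertiary alkyl group arrives on the ketene carbon, so C7 needs no Claisen rearrangement. O4 emerges free and O6 silylated. No metal is used. The way from A1 to the target is one fluoride desilylation without acid. On the placement of the C7 group and on the endgame this alternative is better than the chosen plan.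
- Against: the cycloaddition must form C6–C7 at a ketene carbon bearing both a tertiary alkyl and a heteroaryl group. Productive ring opening needs the furyl group to rotate inward. The electron-rich furan must survive acyl chloride formation and hot amine hydrochloride. Above all, the 5-aryl-7-oxygenated chroman has to exist before the key step, so the regiochemical problem of ring C is moved into the synthesis of A2 and not solved.
- Comparison: structurally the two plans are mirror images. The chosen plan solves ring C by symmetry and leaves C7 to a Claisen step; Alternative 1 does the reverse. Mechanistically both key steps extrapolate known reaction types to a crowded case, and they stand about equal in uncertainty. In step economy A2 needs a furan–chroman biaryl and an α-quaternary acid, so the total should be no shorter.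

**Alternative 2:**
- Cut: three bonds of ring C (C4a–C8a, C5–C6, C7–C8), so that rings C and D disappear together. The precursors are the diyne A5, whose ynol ether oxygen is the future O1, and the ethynylboronate A6.
- Forward key step: Cp*RuCl(cod) would couple the two alkynes of A5 oxidatively to a ruthenacycle, insert A6 and release the arene A4 at room temperature. Oxidation of the C–B bond and removal of the methoxymethyl groups would follow.
- In favour: two rings and three C–C bonds form in one catalytic, neutral step at room temperature, which is more bond-forming power than the chosen key step offers. O1 is built in, so ring D needs no cationic closure. On both points the alternative is better.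
- Against: a tertiary-alkyl ethynyl ether loses alkene to a ketene on mild warming and is hydrated by traces of acid. The boron must end on C7 and not C6, which rests on a steric preference; the chosen plan has no such decision to make. A6 can trimerise with itself. A 1,7-diyne closes less readily than a 1,6-diyne. After the key step, acid has to act while the ring A phenols next to the alkene are free, which is less safe than the chosen endgame.
- Comparison: ring A and ring B still come from the same 2-bromobenzofuran, so the front end is no shorter and the totals should be about equal. Mechanistically the cyclotrimerisation is a well-understood manifold; its weak point is the substrate, not the catalysis.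

**Alternative 3:**
- Cut: C3–C3a of ring B. The precursor is the α-aryloxy-α-aryl acetaldehyde A8, whose ether oxygen is the future furan O1.
- Forward key step: BF3·OEt2 would activate the aldehyde, the one free ortho carbon of the aryl ether would attack it, and loss of water would give A7.
- In favour: Friedel–Crafts cyclodehydration is the best-precedented of the four key steps, and here the alternative is better than the chosen plan. No transition metal is needed. The other ortho carbon is blocked, so regiochemistry is certain. A7 is one debenzylation from the target, a shorter endgame.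
- Against: BF3·OEt2 meets the 2-methylbut-3-en-2-yl group, three benzyl ethers and the tertiary ether of ring D in one flask. A8 is an enolisable α-aryloxy aldehyde that can lose phenoxide or condense with itself. Its C–O bond must be made from the hindered phenol 5 and a secondary benzylic electrophile. The chroman half again needs its own regiocontrolled synthesis.
- Comparison: structurally ring B is made safely but the ring C problem is only relocated. Mechanistically a single electrophilic substitution is simpler and more reliable than a multi-event palladium cycle. In step economy the extra chroman fragment outweighs the short endgame, so the chosen plan should be shorter overall.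

Key step: step 10

Remarks on the chemistry:
- The target has no stereocentre. Dienone 4 is racemic and transient; A2 and A8 are racemic.
- The three components of the key step and its product were compared atom by atom with the target. They agree, and no structure needed correction.
- Assumption: 4-bromo-2-methylbutan-2-ol (15) is bought as a catalogue building block, as are 1, 2 and 12.

## Route

Step 1
Reactants: 1 3,5-bis(benzyloxy)phenol; 2 1-bromo-3-methylbut-2-ene
Product: 3 1,3-bis(benzyloxy)-5-[(3-methylbut-2-en-1-yl)oxy]benzene
Conditions: K2CO3, acetone, reflux
Reagents that add atoms: none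
Why: Williamson ether synthesis; the phenoxide attacks the primary allylic bromide by SN2 at oxygen, which with K2CO3 in a dipolar aprotic solvent is favoured over C-alkylation of the electron-rich ring.

Step 2
Reactants: 3 1,3-bis(benzyloxy)-5-[(3-methylbut-2-en-1-yl)oxy]benzene
Product: 5 3,5-bis(benzyloxy)-2-(2-methylbut-3-en-2-yl)phenol, via ortho-dienone 4 (not isolated)
Conditions: PhNEt2, 190 °C, N2, sealed tube
Reagents that add atoms: none
Why: Aromatic Claisen rearrangement; the [3,3] shift inverts the allyl unit and so joins its dimethyl-substituted carbon to a ring carbon ortho to oxygen (the two ortho carbons are equivalent), and dienone 4 enolises to the phenol; the basic amine solvent holds back acid-catalysed ring closure of the product.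

Step 3
Reactants: 5 3,5-bis(benzyloxy)-2-(2-methylbut-3-en-2-yl)phenol
Product: 7 4,6-bis(benzyloxy)-2-hydroxy-3-(2-methylbut-3-en-2-yl)benzaldehyde, via salicyl alcohol 6 (not isolated)
Conditions: MgCl2, Et3N, (CH2O)n, MeCN, reflux
Reagents that add atoms: paraformaldehyde (reacts as formaldehyde), C=O
Why: Magnesium-mediated ortho-formylation of a phenol (Casnati–Skattebøl type); the magnesium phenoxide delivers formaldehyde to the only free ortho carbon and a second formaldehyde oxidises the benzylic alkoxide of 6 by hydride transfer. The method tolerates an ortho tertiary alkyl group, and the carbon between the benzyloxy groups is left alone because delivery is intramolecular.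

Step 4
Reactants: 7 4,6-bis(benzyloxy)-2-hydroxy-3-(2-methylbut-3-en-2-yl)benzaldehyde
Product: 8 3,5-bis(benzyloxy)-2-(2,2-dibromoethenyl)-6-(2-methylbut-3-en-2-yl)phenol
Conditions: CBr4, PPh3, Et3N, CH2Cl2, 0 °C to rt
Reagents that add atoms: carbon tetrabromide, BrC(Br)(Br)Br
Why: Ramirez dibromo-olefination (first stage of the Corey–Fuchs sequence), a Wittig reaction of the ylide Ph3P=CBr2; it is used on salicylaldehydes with the phenol free when an amine base and excess reagent are present.

Step 5
Reactants: 8 3,5-bis(benzyloxy)-2-(2,2-dibromoethenyl)-6-(2-methylbut-3-en-2-yl)phenol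
Product: 9 4,6-bis(benzyloxy)-2-bromo-7-(2-methylbut-3-en-2-yl)-1-benzofuran
Conditions: CuI (5 mol%), K3PO4, THF, 80 °C
Reagents that add atoms: none
Why: Copper-catalysed intramolecular Ullmann-type C–O coupling of the phenoxide with one vinylic C–Br bond closes the furan (five-membered ring, O1–C2) and leaves the second bromine on C2.

Step 6
Reactants: 9 4,6-bis(benzyloxy)-2-bromo-7-(2-methylbut-3-en-2-yl)-1-benzofuran
Product: 11 2-[4,6-bis(benzyloxy)-7-(2-methylbut-3-en-2-yl)-1-benzofuran-2-yl]-4,4,5,5-tetramethyl-1,3,2-dioxaborolane, via 2-lithiobenzofuran 10 (not isolated)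
Conditions: n-BuLi, THF, −78 °C; then iPrOBpin, −78 °C to rt; aq. NH4Cl
Reagents that add atoms: 2-isopropoxy-4,4,5,5-tetramethyl-1,3,2-dioxaborolane, CC(C)OB1OC(C)(C)C(C)(C)O1
Why: Bromine–lithium exchange at −78 °C is faster than deprotonation of benzylic or ring C–H bonds; aryllithium 10 adds to the borate ester, which loses isopropoxide to give the pinacol boronate.

Step 7
Reactants: 12 1-iodo-3,5-dimethoxybenzene
Product: 13 5-iodobenzene-1,3-diol
Conditions: BBr3, CH2Cl2, −78 °C to rt; then H2O
Reagents that add atoms: none
Why: Lewis-acid cleavage of aryl methyl ethers by BBr3 (bromide attacks the methyl group of the boron-complexed ether); the aryl iodide is inert.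

Step 8
Reactants: 13 5-iodobenzene-1,3-diol
Product: 14 1-iodo-3,5-bis(methoxymethoxy)benzene
Conditions: MOMCl, iPr2NEt, CH2Cl2, 0 °C to rt
Reagents that add atoms: chloromethyl methyl ether, COCCl
Why: O-alkylation of both phenols by the oxocarbenium-type electrophile gives base-stable acetal ethers that are small beside the C–H bond to be metalated later.

Step 9
Reactants: 15 4-bromo-2-methylbutan-2-ol
Product: 16 [(4-bromo-2-methylbutan-2-yl)oxy]triethylsilane
Conditions: TESOTf, 2,6-lutidine, CH2Cl2, −78 to 0 °C
Reagents that add atoms: triethylsilyl trifluoromethanesulfonate, CC[Si](CC)(CC)OS(=O)(=O)C(F)(F)F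
Why: Silylation of a tertiary alcohol with a silyl triflate and a hindered pyridine base; the primary bromide is untouched, and the silyl ether later stops carbonate from closing the bromo alcohol to an oxetane.

Step 10
Reactants: 14 1-iodo-3,5-bis(methoxymethoxy)benzene; 16 [(4-bromo-2-methylbutan-2-yl)oxy]triethylsilane; 11 2-[4,6-bis(benzyloxy)-7-(2-methylbut-3-en-2-yl)-1-benzofuran-2-yl]-4,4,5,5-tetramethyl-1,3,2-dioxaborolane
Product: 17 4,6-bis(benzyloxy)-2-{3,5-bis(methoxymethoxy)-2-[3-methyl-3-(triethylsilyloxy)butyl]phenyl}-7-(2-methylbut-3-en-2-yl)-1-benzofuran
Conditions: Pd(OAc)2 (10 mol%), tri(2-furyl)phosphine (20 mol%), 1-methylbicyclo[2.2.1]hept-2-ene (1.5 equiv), Cs2CO3 (3 equiv), 1,4-dioxane, H2O (5 equiv), 80 °C; 16 (1.05 equiv); 11 (1.3 equiv) added over 6 h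
Reagents that add atoms: none
Why: Proposed new method: zerovalent palladium inserts into the C–I bond of 14, the strained alkene of the norbornene inserts into the aryl–palladium bond, and carbonate-assisted metalation of the ortho C–H closes a five-membered aryl–norbornyl palladacycle of divalent palladium. Oxidative addition of the primary bromide 16 gives a tetravalent palladium intermediate whose reductive elimination forms the aryl–CH2 bond (chroman C4a–C4); β-carbon elimination then expels the norbornene, and the ortho-alkylated arylpalladium species transmetalates with 11 and reductively eliminates to the biaryl bond (benzofuran C2 to chroman C5). The closest known reaction type is the palladium/norbornene (Catellani) ortho-alkylation of aryl iodides by primary alkyl halides with Suzuki-type ipso termination, together with mono-ortho-functionalisation of ortho-unsubstituted aryl iodides by bridgehead-substituted norbornenes; new here is their combination on an iodide whose two ortho C–H bonds are each flanked by an alkoxy group. No ring is closed and no stereocentre is formed. Regiochemistry needs no control because the two ortho positions of 14 are related by symmetry. The selectivity needed is one alkylation and not two, and alkylation before biaryl coupling. The bridgehead methyl group of the mediator should make norbornene extrusion from the mono-alkylated intermediate faster than a second C–H metalation, the remaining ortho C–H is shielded by its neighbouring methoxymethoxy group, and 16 is held near one equivalent. The slowly transmetalating pinacol ester is added slowly so that direct coupling of the first arylpalladium iodide stays behind norbornene insertion, and the crowded alkene of 11 cannot compete with norbornene for insertion.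

Step 11
Reactants: 17 4,6-bis(benzyloxy)-2-{3,5-bis(methoxymethoxy)-2-[3-methyl-3-(triethylsilyloxy)butyl]phenyl}-7-(2-methylbut-3-en-2-yl)-1-benzofuran
Product: 19 5-[4,6-bis(benzyloxy)-7-(2-methylbut-3-en-2-yl)-1-benzofuran-2-yl]-2,2-dimethyl-3,4-dihydro-2H-chromen-7-ol, via triol 18 (not isolated)
Conditions: HCl (1.25 M in MeOH), THF, 45 °C; evaporate; then p-TsOH·H2O (10 mol%), toluene, 60 °C
Reagents that add atoms: none
Why: Acid-catalysed methanolysis removes both methoxymethyl acetals and the silyl ether (methanol traps the methoxymethyl cation); the tertiary alcohol of 18 then ionises and the only adjacent phenol captures the cation (six-membered ring, O1–C2 of ring D). The benzyl ethers keep O4 and O6 away from the alkene, and a monosubstituted alkene should not be protonated by catalytic sulfonic acid at this temperature.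

Step 12
Reactants: 19 5-[4,6-bis(benzyloxy)-7-(2-methylbut-3-en-2-yl)-1-benzofuran-2-yl]-2,2-dimethyl-3,4-dihydro-2H-chromen-7-ol
Product: 20 2-(7-hydroxy-2,2-dimethyl-3,4-dihydro-2H-chromen-5-yl)-7-(2-methylbut-3-en-2-yl)-1-benzofuran-4,6-diol
Conditions: BCl3 (1 M in CH2Cl2), C6HMe5, CH2Cl2, −78 °C; CHCl3/MeOH quench at −78 °C
Reagents that add atoms: none
Why: Lewis-acid debenzylation of aryl benzyl ethers with pentamethylbenzene as a non-coordinating scavenger of the benzyl cation; at −78 °C the alkene and the tertiary ether of ring D should survive, and hydrogenolysis is avoided because it would saturate the alkene.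

## Compound list

1 | 3,5-bis(benzyloxy)phenol | Oc1cc(OCc2ccccc2)cc(OCc2ccccc2)c1 | starting material
2 | 1-bromo-3-methylbut-2-ene | CC(C)=CCBr | starting material
3 | 1,3-bis(benzyloxy)-5-[(3-methylbut-2-en-1-yl)oxy]benzene | CC(C)=CCOc1cc(OCc2ccccc2)cc(OCc2ccccc2)c1 | intermediate
4 | 3,5-bis(benzyloxy)-6-(2-methylbut-3-en-2-yl)cyclohexa-2,4-dien-1-one (racemic, transient) | O=C1C=C(OCc2ccccc2)C=C(OCc2ccccc2)C1C(C)(C)C=C | intermediate
5 | 3,5-bis(benzyloxy)-2-(2-methylbut-3-en-2-yl)phenol | C=CC(C)(C)c1c(O)cc(OCc2ccccc2)cc1OCc1ccccc1 | intermediate
6 | 3,5-bis(benzyloxy)-2-(hydroxymethyl)-6-(2-methylbut-3-en-2-yl)phenol (present as its magnesium salt) | C=CC(C)(C)c1c(O)c(CO)c(OCc2ccccc2)cc1OCc1ccccc1 | intermediate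
7 | 4,6-bis(benzyloxy)-2-hydroxy-3-(2-methylbut-3-en-2-yl)benzaldehyde | C=CC(C)(C)c1c(O)c(C=O)c(OCc2ccccc2)cc1OCc1ccccc1 | intermediate
8 | 3,5-bis(benzyloxy)-2-(2,2-dibromoethenyl)-6-(2-methylbut-3-en-2-yl)phenol | C=CC(C)(C)c1c(O)c(C=C(Br)Br)c(OCc2ccccc2)cc1OCc1ccccc1 | intermediate
9 | 4,6-bis(benzyloxy)-2-bromo-7-(2-methylbut-3-en-2-yl)-1-benzofuran | C=CC(C)(C)c1c(OCc2ccccc2)cc(OCc2ccccc2)c2cc(Br)oc12 | intermediate
10 | [4,6-bis(benzyloxy)-7-(2-methylbut-3-en-2-yl)-1-benzofuran-2-yl]lithium | C=CC(C)(C)c1c(OCc2ccccc2)cc(OCc2ccccc2)c2cc([Li])oc12 | intermediate
11 | 2-[4,6-bis(benzyloxy)-7-(2-methylbut-3-en-2-yl)-1-benzofuran-2-yl]-4,4,5,5-tetramethyl-1,3,2-dioxaborolane | C=CC(C)(C)c1c(OCc2ccccc2)cc(OCc2ccccc2)c2cc(B3OC(C)(C)C(C)(C)O3)oc12 | intermediate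
12 | 1-iodo-3,5-dimethoxybenzene | COc1cc(I)cc(OC)c1 | starting material
13 | 5-iodobenzene-1,3-diol | Oc1cc(O)cc(I)c1 | intermediate
14 | 1-iodo-3,5-bis(methoxymethoxy)benzene | COCOc1cc(I)cc(OCOC)c1 | intermediate
15 | 4-bromo-2-methylbutan-2-ol | CC(C)(O)CCBr | starting material
16 | [(4-bromo-2-methylbutan-2-yl)oxy]triethylsilane | CC(C)(CCBr)O[Si](CC)(CC)CC | intermediate
17 | 4,6-bis(benzyloxy)-2-{3,5-bis(methoxymethoxy)-2-[3-methyl-3-(triethylsilyloxy)butyl]phenyl}-7-(2-methylbut-3-en-2-yl)-1-benzofuran | C=CC(C)(C)c1c(OCc2ccccc2)cc(OCc2ccccc2)c2cc(-c3cc(OCOC)cc(OCOC)c3CCC(C)(C)O[Si](CC)(CC)CC)oc12 | intermediate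
18 | 5-[4,6-bis(benzyloxy)-7-(2-methylbut-3-en-2-yl)-1-benzofuran-2-yl]-4-(3-hydroxy-3-methylbutyl)benzene-1,3-diol | C=CC(C)(C)c1c(OCc2ccccc2)cc(OCc2ccccc2)c2cc(-c3cc(O)cc(O)c3CCC(C)(C)O)oc12 | intermediate
19 | 5-[4,6-bis(benzyloxy)-7-(2-methylbut-3-en-2-yl)-1-benzofuran-2-yl]-2,2-dimethyl-3,4-dihydro-2H-chromen-7-ol | C=CC(C)(C)c1c(OCc2ccccc2)cc(OCc2ccccc2)c2cc(-c3cc(O)cc4c3CCC(C)(C)O4)oc12 | intermediate
20 | 2-(7-hydroxy-2,2-dimethyl-3,4-dihydro-2H-chromen-5-yl)-7-(2-methylbut-3-en-2-yl)-1-benzofuran-4,6-diol | C=CC(C)(C)c1c(O)cc(O)c2cc(-c3cc(O)cc4c3CCC(C)(C)O4)oc12 | target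

## Step count and risk

Total: 12 steps. Longest linear sequence: 9 steps (steps 1 to 6, then 10, 11 and 12).

**Step 10 (key step, bears the label "Proposed new method:").** Three things can go wrong:
- direct biaryl coupling of the first arylpalladium iodide with 11 before norbornene insertion;
- sluggish metalation of a C–H bond that has an alkoxy neighbour, leaving norbornene-containing products;
- a second alkylation, or protodeboronation of the electron-rich heteroaryl boronate.

The fallback uses three known reactions. It sets out from 14 and returns at 17. NBS in MeCN should brominate 14 at the carbon between iodine and a methoxymethoxy group (para to the other one), giving 2-bromo-1-iodo-3,5-bis(methoxymethoxy)benzene F1. Suzuki–Miyaura coupling of F1 with 11 (Pd(PPh3)4, K3PO4, dioxane/H2O, 60 °C) should take place at the more reactive C–I bond and give 4,6-bis(benzyloxy)-2-[2-bromo-3,5-bis(methoxymethoxy)phenyl]-7-(2-methylbut-3-en-2-yl)-1-benzofuran F2. Negishi coupling of F2 (Pd(OAc)2, SPhos, THF, 50 °C) with bromo[3-methyl-3-(triethylsilyloxy)butyl]zinc F3, made from 16 with zinc dust and catalytic iodine in DMA, should then give 17.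

**Step 2.** The first-formed phenol can react further at 190 °C (hydrogen shift of the abnormal Claisen type, closure of the phenol onto the alkene), and dienone 4 can undergo a second [3,3] shift to the para carbon. The fallback interrupts the rearrangement by acylation. It sets out from 3 and returns at 5. Heating 3 with Ac2O and NaOAc in PhNEt2 should trap the phenol as it forms as 3,5-bis(benzyloxy)-2-(2-methylbut-3-en-2-yl)phenyl acetate F4, which cannot undergo the secondary reactions. K2CO3 in MeOH at room temperature then gives 5.

**Step 4.** The aldehyde is flanked by two oxygens and deactivated by three donors, so addition of the weakly nucleophilic dibromomethylene ylide may be slow, and the phenol may quench the ylide. The fallback builds ring B without bromine. It sets out from 7 and returns at 10. A Wittig reaction with the more nucleophilic ylide from MeOCH2PPh3Cl and KOtBu (THF, 0 °C to rt) should give 3,5-bis(benzyloxy)-2-(2-methoxyethenyl)-6-(2-methylbut-3-en-2-yl)phenol F5 as an E/Z mixture. Catalytic p-TsOH·H2O in toluene at 50 °C should close it to the cyclic acetal and eliminate methanol to 4,6-bis(benzyloxy)-7-(2-methylbut-3-en-2-yl)-1-benzofuran F6. n-BuLi in THF at −78 °C deprotonates C2 of F6 to give 10, which is borylated as in step 6.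

**Step 11.** Possible failures are acid-induced loss or migration of the 2-methylbut-3-en-2-yl group through ipso-protonation, alkylation of the freed resorcinol by formaldehyde equivalents, and incomplete ring closure through capture of the cation by methanol. The fallback separates the deprotections and avoids protic acidolysis of the acetals. It sets out from 17 and returns at 18. TBAF in THF should remove the silyl group and give 4-{2-[4,6-bis(benzyloxy)-7-(2-methylbut-3-en-2-yl)-1-benzofuran-2-yl]-4,6-bis(methoxymethoxy)phenyl}-2-methylbutan-2-ol F7. ZnBr2 with n-PrSH in CH2Cl2 at 0 °C should then transfer the methoxymethyl groups to the thiol within minutes and give 18, which is closed as in the second stage of step 11.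

**Step 12.** The Lewis acid may open the tertiary ether of ring D, or add the freed O6 phenol across the neighbouring alkene during warming or quench. The fallback replaces electrophilic cleavage by nucleophilic dealkylation. It sets out from 19 and returns at 20. Sodium ethanethiolate (NaSEt) in DMF at 110 °C should remove both benzyl groups by SN2 attack at the benzylic carbons under basic conditions that leave the alkene and ring D alone. This fallback makes no new intermediate (F0).

## Further compounds

F1 | step 10 | 2-bromo-1-iodo-3,5-bis(methoxymethoxy)benzene | COCOc1cc(I)c(Br)c(OCOC)c1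
F2 | step 10 | 4,6-bis(benzyloxy)-2-[2-bromo-3,5-bis(methoxymethoxy)phenyl]-7-(2-methylbut-3-en-2-yl)-1-benzofuran | C=CC(C)(C)c1c(OCc2ccccc2)cc(OCc2ccccc2)c2cc(-c3cc(OCOC)cc(OCOC)c3Br)oc12
F3 | step 10 | bromo[3-methyl-3-(triethylsilyloxy)butyl]zinc | CC(C)(CC[Zn]Br)O[Si](CC)(CC)CC
F4 | step 2 | 3,5-bis(benzyloxy)-2-(2-methylbut-3-en-2-yl)phenyl acetate | C=CC(C)(C)c1c(OC(C)=O)cc(OCc2ccccc2)cc1OCc1ccccc1
F5 | step 4 | 3,5-bis(benzyloxy)-2-(2-methoxyethenyl)-6-(2-methylbut-3-en-2-yl)phenol (E/Z mixture) | C=CC(C)(C)c1c(O)c(C=COC)c(OCc2ccccc2)cc1OCc1ccccc1
F6 | step 4 | 4,6-bis(benzyloxy)-7-(2-methylbut-3-en-2-yl)-1-benzofuran | C=CC(C)(C)c1c(OCc2ccccc2)cc(OCc2ccccc2)c2ccoc12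
F7 | step 11 | 4-{2-[4,6-bis(benzyloxy)-7-(2-methylbut-3-en-2-yl)-1-benzofuran-2-yl]-4,6-bis(methoxymethoxy)phenyl}-2-methylbutan-2-ol | C=CC(C)(C)c1c(OCc2ccccc2)cc(OCc2ccccc2)c2cc(-c3cc(OCOC)cc(OCOC)c3CCC(C)(C)O)oc12
F0 | step 12 | none | none
A1 | alternative 1 | 2-[2,2-dimethyl-7-(triisopropylsilyloxy)chroman-5-yl]-7-(2-methylbut-3-en-2-yl)-6-(triisopropylsilyloxy)benzofuran-4-ol | C=CC(C)(C)c1c(O[Si](C(C)C)(C(C)C)C(C)C)cc(O)c2cc(-c3cc(O[Si](C(C)C)(C(C)C)C(C)C)cc4c3CCC(C)(C)O4)oc12
A2 | alternative 1 | 2-{5-[2,2-dimethyl-7-(triisopropylsilyloxy)chroman-5-yl]furan-2-yl}-3,3-dimethylpent-4-enoyl chloride (racemic) | C=CC(C)(C)C(C(=O)Cl)c1ccc(-c2cc(O[Si](C(C)C)(C(C)C)C(C)C)cc3c2CCC(C)(C)O3)o1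
A3 | alternative 1 | (triisopropylsilyloxy)ethyne | C#CO[Si](C(C)C)(C(C)C)C(C)C
A4 | alternative 2 | 2-{5-[4,6-bis(methoxymethoxy)-7-(2-methylbut-3-en-2-yl)benzofuran-2-yl]-2,2-dimethylchroman-7-yl}-4,4,5,5-tetramethyl-1,3,2-dioxaborolane | C=CC(C)(C)c1c(OCOC)cc(OCOC)c2cc(-c3cc(B5OC(C)(C)C(C)(C)O5)cc4c3CCC(C)(C)O4)oc12
A5 | alternative 2 | 2-[5-(ethynyloxy)-5-methylhex-1-yn-1-yl]-4,6-bis(methoxymethoxy)-7-(2-methylbut-3-en-2-yl)-1-benzofuran | C#COC(C)(C)CCC#Cc1cc2c(OCOC)cc(OCOC)c(C(C)(C)C=C)c2o1
A6 | alternative 2 | 2-ethynyl-4,4,5,5-tetramethyl-1,3,2-dioxaborolane | C#CB1OC(C)(C)C(C)(C)O1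
A7 | alternative 3 | 4,6-bis(benzyloxy)-2-[7-(benzyloxy)-2,2-dimethylchroman-5-yl]-7-(2-methylbut-3-en-2-yl)-1-benzofuran | C=CC(C)(C)c1c(OCc2ccccc2)cc(OCc2ccccc2)c2cc(-c3cc(OCc4ccccc4)cc4c3CCC(C)(C)O4)oc12
A8 | alternative 3 | 2-[3,5-bis(benzyloxy)-2-(2-methylbut-3-en-2-yl)phenoxy]-2-[7-(benzyloxy)-2,2-dimethylchroman-5-yl]acetaldehyde (racemic) | O=CC(Oc1cc(OCc2ccccc2)cc(OCc2ccccc2)c1C(C)(C)C=C)c1cc(OCc2ccccc2)cc2c1CCC(C)(C)O2
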